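**Retrosynthetic overview**
1. Target 13 ⇐ chalcone 12 by removal of three MOM groups; 12 ⇐ methyl ketone 8 + aldehyde 10 by Claisen–Schmidt condensation (enone C=C made last).
2. 8 ⇐ 7 by Markovnikov hydration of the isopropenyl group.
3. 7 ⇐ iodophenol 5 + isoprene 6 by enantioselective Pd heteroannulation, forming C3–C3a and O1–C2 and the only ring built in the route, the dihydrofuran ring (both benzene rings are bought).
4. Feature used: C3, C2 and the three carbons of the C(CH3)2OH group are one intact isoprene unit bridging ring carbon C3a and ether oxygen O1; O1 lies para to the acyl-bearing C5, so the phenol that cyclises is the one para to the acetyl group.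
5. 5 ⇐ phloroacetophenone 1 by 4-O-silylation, 2,6-bis-MOM protection, desilylation and mono-iodination.

Key step: step 5

Remark: dihydrobenzofuran numbering (O1, C2, C3, C3a, C4–C7, C7a) is used; the sense of induction of the chiral ligand in step 5 is assumed to be assigned beforehand on a model o-iodophenol, and the ligand antipode that gives (S)-C2 is used.

**Route**

Step 1
Reactants: 1 2,4,6-trihydroxyacetophenone (phloroacetophenone, dried)
Product: 2 1-[2,6-dihydroxy-4-(triisopropylsilyloxy)phenyl]ethanone
Conditions: TIPSCl (1.05 equiv), imidazole, DMF, 0 °C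
Reagents that add atoms: chlorotriisopropylsilane (TIPSCl), CC(C)[Si](Cl)(C(C)C)C(C)C
Why: Regioselective O-silylation should occur at the 4-hydroxyl, which is the most acidic and the only one neither chelated to nor flanked by the acetyl group, and the bulky silyl chloride reinforces this preference.

Step 2
Reactants: 2 1-[2,6-dihydroxy-4-(triisopropylsilyloxy)phenyl]ethanone
Product: 3 1-[2,6-bis(methoxymethoxy)-4-(triisopropylsilyloxy)phenyl]ethanone
Conditions: NaH (2.3 equiv), MOMCl (2.5 equiv), THF, 0 °C → rt
Reagents that add atoms: chloromethyl methyl ether (MOMCl), COCCl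
Why: Williamson-type O-alkylation of the two sodium phenoxides should protect both ortho hydroxyls, since deprotonation breaks the carbonyl chelate and the aryl TIPS ether tolerates NaH in THF.

Step 3
Reactants: 3 1-[2,6-bis(methoxymethoxy)-4-(triisopropylsilyloxy)phenyl]ethanone
Product: 4 1-[4-hydroxy-2,6-bis(methoxymethoxy)phenyl]ethanone
Conditions: TBAF, AcOH (1:1), THF, 0 °C
Reagents that add atoms: none
Why: Fluoride-mediated desilylation should cleave the aryl silyl ether selectively, the MOM acetals being inert to fluoride and the acetic acid buffering the phenoxide.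

Step 4
Reactants: 4 1-[4-hydroxy-2,6-bis(methoxymethoxy)phenyl]ethanone
Product: 5 1-[4-hydroxy-3-iodo-2,6-bis(methoxymethoxy)phenyl]ethanone
Conditions: NIS (1.0 equiv), DMF, −20 → 0 °C, dark
Reagents that add atoms: N-iodosuccinimide (NIS), O=C1CCC(=O)N1I
Why: Electrophilic aromatic iodination should take place ortho to the free phenol, where the two open positions are equivalent by symmetry, and one equivalent of reagent under acid-free conditions limits di-iodination and spares the MOM groups.

Step 5
Reactants: 5 1-[4-hydroxy-3-iodo-2,6-bis(methoxymethoxy)phenyl]ethanone; 6 isoprene (2-methylbuta-1,3-diene)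
Product: 7 1-[(2S)-4,6-bis(methoxymethoxy)-2-(prop-1-en-2-yl)-2,3-dihydro-1-benzofuran-5-yl]ethanone
Conditions: Pd2(dba)3·CHCl3 (5 mol %), TY-Phos-type chiral sulfinamide monophosphine (12 mol %), PhONa (2 equiv), 6 (5 equiv), CH2Cl2, 40 °C, sealed tube
Reagents that add atoms: none
Why: Pd(0) should add oxidatively into the C–I bond of 5, the aryl group should then migrate onto the terminal CH2 of the monosubstituted double bond of isoprene (C3–C3a bond), and the adjacent phenoxide should attack the internal terminus of the resulting 2-methyl-π-allylpalladium (O1–C2 bond), releasing Pd(0) and 7. The closest known reaction type is the Larock heteroannulation of o-halophenols with 1,3-dienes in its enantioselective Heck/Tsuji–Trost form with chiral sulfinamide–phosphine ligands, which is known for isoprene. The dihydrofuran ring closes in a 5-exo-trig mode on the proximal allyl carbon, in preference to seven-ring formation at the distal CH2 terminus. The C2 stereocentre is catalyst-controlled: the π-allyl can exchange faces by η3–η1–η3 slippage at its unsubstituted CH2 end, so the chiral ligand decides the configuration at C–O bond formation. The step needs insertion at the less substituted alkene (secured by the vinyl versus isopropenyl difference in isoprene), O-attack at the internal allyl carbon (secured by five-ring formation) and a single ring-fusion isomer (secured because both hydroxyls ortho to the acetyl group are MOM ethers, leaving only the phenol para to the acetyl group, which is acidic enough to be fully ionised by PhONa).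

Step 6
Reactants: 7 1-[(2S)-4,6-bis(methoxymethoxy)-2-(prop-1-en-2-yl)-2,3-dihydro-1-benzofuran-5-yl]ethanone
Product: 8 1-[(2S)-2-(2-hydroxypropan-2-yl)-4,6-bis(methoxymethoxy)-2,3-dihydro-1-benzofuran-5-yl]ethanone
Conditions: Mn(dpm)3 (cat.), PhSiH3, O2 (1 atm), i-PrOH/CH2Cl2, 0 °C → rt
Reagents that add atoms: dioxygen, O=O
Why: Mukaiyama hydration (metal-hydride hydrogen-atom transfer to the terminal CH2, O2 capture of the tertiary radical and O–O reduction by the silane) should give the Markovnikov tertiary alcohol without touching the aryl ketone, the MOM acetals or the C2 stereocentre, and it is placed before the enone is made because an enone would be reduced under these conditions.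

Step 7
Reactants: 9 4-hydroxybenzaldehyde
Product: 10 4-(methoxymethoxy)benzaldehyde
Conditions: MOMCl, i-Pr2NEt, CH2Cl2, 0 °C → rt
Reagents that add atoms: chloromethyl methyl ether (MOMCl), COCCl
Why: O-alkylation of the acidic, unhindered phenol with MOMCl and a tertiary amine base should give the MOM ether, so that the aldehyde is not deactivated as a phenoxide in the condensation.

Step 8
Reactants: 8 1-[(2S)-2-(2-hydroxypropan-2-yl)-4,6-bis(methoxymethoxy)-2,3-dihydro-1-benzofuran-5-yl]ethanone; 10 4-(methoxymethoxy)benzaldehyde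
Product: 12 (2E)-1-[(2S)-2-(2-hydroxypropan-2-yl)-4,6-bis(methoxymethoxy)-2,3-dihydro-1-benzofuran-5-yl]-3-[4-(methoxymethoxy)phenyl]prop-2-en-1-one, via aldol adduct 11 (not isolated)
Conditions: KOH, EtOH/H2O, rt
Reagents that add atoms: none
Why: Claisen–Schmidt condensation of the methyl ketone enolate with the non-enolisable aldehyde, followed by E1cB dehydration of the aldol adduct, should give the thermodynamically favoured (E)-enone, with the MOM ethers, the tertiary alcohol and the non-acidic C2 centre unaffected by base.

Step 9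
Reactants: 12 (2E)-1-[(2S)-2-(2-hydroxypropan-2-yl)-4,6-bis(methoxymethoxy)-2,3-dihydro-1-benzofuran-5-yl]-3-[4-(methoxymethoxy)phenyl]prop-2-en-1-one
Product: 13 (2E)-1-[(2S)-4,6-dihydroxy-2-(2-hydroxypropan-2-yl)-2,3-dihydro-1-benzofuran-5-yl]-3-(4-hydroxyphenyl)prop-2-en-1-one
Conditions: HCl (3 M in MeOH), MeOH, rt, stopped as soon as the last MOM group is gone
Reagents that add atoms: none
Why: Acid-catalysed acetal methanolysis should remove all three MOM groups at room temperature (the two ortho to the carbonyl fastest, by chelation assistance), which keeps the tertiary alcohol, whose ionisation is disfavoured by the adjacent ether oxygen, and limits acid-promoted chalcone-to-flavanone cyclisation.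

**Compound list**
1 | 2,4,6-trihydroxyacetophenone (phloroacetophenone) | CC(=O)c1c(O)cc(O)cc1O | starting material
2 | 1-[2,6-dihydroxy-4-(triisopropylsilyloxy)phenyl]ethanone | CC(=O)c1c(O)cc(O[Si](C(C)C)(C(C)C)C(C)C)cc1O | intermediate
3 | 1-[2,6-bis(methoxymethoxy)-4-(triisopropylsilyloxy)phenyl]ethanone | CC(=O)c1c(OCOC)cc(O[Si](C(C)C)(C(C)C)C(C)C)cc1OCOC | intermediate
4 | 1-[4-hydroxy-2,6-bis(methoxymethoxy)phenyl]ethanone | CC(=O)c1c(OCOC)cc(O)cc1OCOC | intermediate
5 | 1-[4-hydroxy-3-iodo-2,6-bis(methoxymethoxy)phenyl]ethanone | CC(=O)c1c(OCOC)cc(O)c(I)c1OCOC | intermediate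
6 | isoprene (2-methylbuta-1,3-diene) | C=CC(C)=C | starting material
7 | 1-[(2S)-4,6-bis(methoxymethoxy)-2-(prop-1-en-2-yl)-2,3-dihydro-1-benzofuran-5-yl]ethanone | C=C(C)[C@@H]1Cc2c(cc(OCOC)c(C(C)=O)c2OCOC)O1 | intermediate
8 | 1-[(2S)-2-(2-hydroxypropan-2-yl)-4,6-bis(methoxymethoxy)-2,3-dihydro-1-benzofuran-5-yl]ethanone | CC(C)(O)[C@@H]1Cc2c(cc(OCOC)c(C(C)=O)c2OCOC)O1 | intermediate
9 | 4-hydroxybenzaldehyde | O=Cc1ccc(O)cc1 | starting material
10 | 4-(methoxymethoxy)benzaldehyde | COCOc1ccc(C=O)cc1 | intermediate
11 | 3-hydroxy-1-[(2S)-2-(2-hydroxypropan-2-yl)-4,6-bis(methoxymethoxy)-2,3-dihydro-1-benzofuran-5-yl]-3-[4-(methoxymethoxy)phenyl]propan-1-one (aldol adduct, both carbinol epimers) | CC(C)(O)[C@@H]1Cc2c(cc(OCOC)c(C(=O)CC(O)c3ccc(OCOC)cc3)c2OCOC)O1 | intermediate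
12 | (2E)-1-[(2S)-2-(2-hydroxypropan-2-yl)-4,6-bis(methoxymethoxy)-2,3-dihydro-1-benzofuran-5-yl]-3-[4-(methoxymethoxy)phenyl]prop-2-en-1-one | CC(C)(O)[C@@H]1Cc2c(cc(OCOC)c(C(=O)/C=C/c3ccc(OCOC)cc3)c2OCOC)O1 | intermediate
13 | (2E)-1-[(2S)-4,6-dihydroxy-2-(2-hydroxypropan-2-yl)-2,3-dihydro-1-benzofuran-5-yl]-3-(4-hydroxyphenyl)prop-2-en-1-one | CC(C)(O)[C@@H]1Cc2c(cc(O)c(C(=O)/C=C/c3ccc(O)cc3)c2O)O1 | target

**Step count**
Total steps: 9. Longest linear sequence: 8 (steps 1–6, 8, 9); step 7 is a one-step side branch.

**Steps most likely to fail, with fallbacks**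

Step 5. Oxidative addition at an aryl iodide flanked by two oxygen substituents may be slow and lead to protodeiodination. Iodide-bound palladium may also erode enantiofacial control, and some insertion may occur at the isopropenyl end of the diene. Fallback, setting out from 5 and coming back to the route at 8 (so that step 6 is bypassed as well): the phenol of 5 would be silylated (TBSCl, imidazole, DMF) to 1-[4-(tert-butyldimethylsilyloxy)-3-iodo-2,6-bis(methoxymethoxy)phenyl]ethanone F1. Stille coupling with tributyl(3-methylbut-2-en-1-yl)stannane (Pd(PPh3)4, DMF, 90 °C) should give the ortho-prenyl arene 1-[4-(tert-butyldimethylsilyloxy)-2,6-bis(methoxymethoxy)-3-(3-methylbut-2-en-1-yl)phenyl]ethanone F2. Shi asymmetric epoxidation (fructose-derived ketone of the antipode that leads to the (R)-epoxide, Oxone, K2CO3 buffer, MeCN/dimethoxymethane/H2O, 0 °C) should give 1-[4-(tert-butyldimethylsilyloxy)-3-{[(2R)-3,3-dimethyloxiran-2-yl]methyl}-2,6-bis(methoxymethoxy)phenyl]ethanone F3. TBAF in THF would then free the phenoxide, which should open the epoxide 5-exo at the secondary carbon with inversion and give 8 with (S)-C2.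

Step 9. Once an ortho hydroxyl is freed, acid-promoted oxa-Michael closure of the 2'-hydroxychalcone to flavanones may compete, and prolonged acid may solvolyse the tertiary alcohol. Fallback, setting out from 8 and coming back at 13: the two MOM ethers would be removed before any enone exists (HCl, MeOH, rt) to give 1-[(2S)-4,6-dihydroxy-2-(2-hydroxypropan-2-yl)-2,3-dihydro-1-benzofuran-5-yl]ethanone F4. F4 would be condensed with unprotected 4-hydroxybenzaldehyde 9 in concentrated aqueous KOH/EtOH, where the chalcone is held as its open polyphenoxide. Rapid acidification of the cold mixture should then give 13 directly, with no acid treatment of a protected chalcone.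

Step 2. Alkylation of the second, chelated hydroxyl may stay incomplete, and under the strongly basic conditions the silyl group may be lost or transferred, so that MOM ends up on the 4-oxygen. Fallback, setting out from 1 and coming back at 4: selective 4-O-benzylation (BnBr, 1 equiv, K2CO3, acetone) should give 1-[4-(benzyloxy)-2,6-dihydroxyphenyl]ethanone F5. Exhaustive MOM protection under forcing conditions that a benzyl ether tolerates (NaH, MOMCl, DMF) should give 1-[4-(benzyloxy)-2,6-bis(methoxymethoxy)phenyl]ethanone F6. Hydrogenolysis (H2, Pd/C, EtOAc) should then give 4.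

**Further compounds**
F1 | step 5 | 1-[4-(tert-butyldimethylsilyloxy)-3-iodo-2,6-bis(methoxymethoxy)phenyl]ethanone | CC(=O)c1c(OCOC)cc(O[Si](C)(C)C(C)(C)C)c(I)c1OCOC
F2 | step 5 | 1-[4-(tert-butyldimethylsilyloxy)-2,6-bis(methoxymethoxy)-3-(3-methylbut-2-en-1-yl)phenyl]ethanone | CC(=O)c1c(OCOC)cc(O[Si](C)(C)C(C)(C)C)c(CC=C(C)C)c1OCOC
F3 | step 5 | 1-[4-(tert-butyldimethylsilyloxy)-3-{[(2R)-3,3-dimethyloxiran-2-yl]methyl}-2,6-bis(methoxymethoxy)phenyl]ethanone | CC(=O)c1c(OCOC)cc(O[Si](C)(C)C(C)(C)C)c(C[C@H]2OC2(C)C)c1OCOC
F4 | step 9 | 1-[(2S)-4,6-dihydroxy-2-(2-hydroxypropan-2-yl)-2,3-dihydro-1-benzofuran-5-yl]ethanone | CC(C)(O)[C@@H]1Cc2c(cc(O)c(C(C)=O)c2O)O1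
F5 | step 2 | 1-[4-(benzyloxy)-2,6-dihydroxyphenyl]ethanone | CC(=O)c1c(O)cc(OCc2ccccc2)cc1O
F6 | step 2 | 1-[4-(benzyloxy)-2,6-bis(methoxymethoxy)phenyl]ethanone | CC(=O)c1c(OCOC)cc(OCc2ccccc2)cc1OCOC
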